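**Plan** (prostanoid numbering: ester carbon C1, ring C8–C12, C9 = ketone, C10 = C–Br, C12 = carbinol)
- Cuts: C7=C8 (aldol condensation with a C1–C7 aldehyde), C14=C15 (Z-Wittig), then in the ring C9–C10 and C10–C11 (C10 leaves with its bromine as dibromocarbene, five-ring → four-ring), finally C8–C9 and C11–C12 (dichloroketene + enol ether).
- Enabling feature: the α-bromo-enone O=C9–C10(Br)=C11H is the retron of a dibromocarbene adduct across the enol bond C9=C11 of a cyclobutanone. The 3-oxygenated quaternary C12 of that cyclobutanone is the retron of a ketene/enol-ether (2+2) cycloaddition.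
- Forward order of rings: cyclobutanone by (2+2) → regiodefined silyl enol ether (chlorine as marker) → transient cyclopropane → cyclopentenone by one-carbon enlargement. Then ω-chain (ozonolysis, Wittig), α-chain (aldol, E1cB), global desilylation.
- Helpers: the two chlorines (removed in steps 4/5), the silyl enol ether (lost in step 6), the chiral inductor (removed in step 7).
- Stereochemistry: C12 from the inductor-controlled cycloaddition, fixed in sense by which α-carbon becomes the enol carbon; C5/C6 from 2-deoxy-L-ribose; 17Z from (Z)-hex-3-en-1-ol; 14Z from the salt-free Wittig; 7Z from the E1cB elimination under allylic-strain control.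

Key step: step 6

Assumption: inductor 1 is taken to shield one face of enol ether 4 and is used as the enantiomer that leads to (S)-5; both enantiomers of the alcohol are commercial.

**Step 1**
Reactants: 1 1-(2,4,6-triisopropylphenyl)ethanol, of the enantiomeric series that gives (S)-5; 2 but-3-enoic acid
Product: 3 1-(2,4,6-triisopropylphenyl)ethyl but-3-enoate
Conditions: DCC, DMAP (cat.), CH2Cl2, 0 °C → rt
Reagents that add atoms: none
Why: Steglich esterification of a hindered secondary alcohol; low temperature and only catalytic DMAP should keep the β,γ-double bond out of conjugation.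

**Step 2**
Reactants: 3 1-(2,4,6-triisopropylphenyl)ethyl but-3-enoate
Product: 4 1,3,5-triisopropyl-2-[1-(penta-1,4-dien-2-yloxy)ethyl]benzene
Conditions: Cp2TiMe2, toluene–THF, 65 °C, dark
Reagents that add atoms: dimethyltitanocene [CH3-].[CH3-].[Ti+4].c1cc[cH-]c1.c1cc[cH-]c1
Why: Petasis methylenation (titanium methylidene, oxatitanacyclobutane) converts the ester carbonyl into the 1,1-disubstituted enol ether under non-basic conditions, so the skipped diene should not isomerise.

**Step 3**
Reactants: 4 1,3,5-triisopropyl-2-[1-(penta-1,4-dien-2-yloxy)ethyl]benzene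
Product: 5 (S)-3-allyl-2,2-dichloro-3-[1-(2,4,6-triisopropylphenyl)ethoxy]cyclobutan-1-one
Conditions: Cl3CCOCl, Zn–Cu, POCl3, Et2O, 0 °C → rt
Reagents that add atoms: trichloroacetyl chloride ClC(=O)C(Cl)(Cl)Cl
Why: Ketene–enol ether (2+2) cycloaddition: dichloroketene made in situ should react with the electron-rich enol ether in preference to the monosubstituted alkene, the CH2 terminus bonding to the ketene carbonyl carbon so that the oxygenated carbon becomes C3; the aryl group of the inductor shields one face and sets this quaternary centre (C12 of the target), and the minor diastereomer can be removed at any stage up to 9 because the inductor is still attached.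

**Step 4**
Reactants: 5 (S)-3-allyl-2,2-dichloro-3-[1-(2,4,6-triisopropylphenyl)ethoxy]cyclobutan-1-one
Product: 6 (2RS,3S)-3-allyl-2-chloro-3-[1-(2,4,6-triisopropylphenyl)ethoxy]cyclobutan-1-one
Conditions: Zn, AcOH, TMEDA, EtOH, 0 °C
Reagents that add atoms: none
Why: Buffered zinc reduction of an α,α-dichloroketone (zinc enolate, protonation) should stop at the monochloride, and the four-membered zinc enolate is expected to be protonated and not to expel the β-alkoxy group, because that would give a cyclobutenone.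

**Step 5**
Reactants: 6 (2RS,3S)-3-allyl-2-chloro-3-[1-(2,4,6-triisopropylphenyl)ethoxy]cyclobutan-1-one
Product: 7 {[(S)-3-allyl-3-[1-(2,4,6-triisopropylphenyl)ethoxy]cyclobut-1-en-1-yl]oxy}trimethylsilane
Conditions: Zn, TMSCl, TMEDA, Et2O, 0 °C → rt
Reagents that add atoms: chlorotrimethylsilane C[Si](C)(C)Cl
Why: Reductive silylation of an α-haloketone gives the silyl enol ether regiospecifically at the carbon that carried chlorine, which tells apart the two α-carbons that would be diastereotopic in the chlorine-free ketone.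

**Step 6**
Reactants: 7 {[(S)-3-allyl-3-[1-(2,4,6-triisopropylphenyl)ethoxy]cyclobut-1-en-1-yl]oxy}trimethylsilane
Product: 9 (S)-4-allyl-2-bromo-4-[1-(2,4,6-triisopropylphenyl)ethoxy]cyclopent-2-en-1-one, via dibromohousane 8 (not isolated)
Conditions: CHBr3, KOtBu (added last, slowly), pentane, −30 °C → rt
Reagents that add atoms: bromoform BrC(Br)Br
Why: Singlet dibromocarbene adds in a cheletropic (2+1) step to the strained, oxygen-activated enol bond C9=C11 of 7 to give the 1-siloxy-5,5-dibromobicyclo[2.1.0]pentane 8; its central bond then opens in a disrotatory cyclopropyl-to-allyl-cation electrocyclic process with loss of the endo bromide, pushed by the siloxy lone pair, and bromide removes the silyl group from the 2-siloxyallyl cation to leave the 2-bromocyclopent-2-enone. The closest known reaction type is the dihalocarbene ring enlargement of cyclic trimethylsilyl enol ethers to 2-halocycloalk-2-enones. The only ring that is closed is the three-membered one, by concerted (2+1) addition; the five-membered ring is not formed by cyclisation but from the four-membered ring by cleavage of the shared C9–C11 bond, with C10 and its bromine inserted. No stereocentre is formed: both cyclopropane carbons end up sp2, so the face of carbene attack is irrelevant, and C12 keeps the configuration set in step 3. The step needs chemoselectivity for the enol ether over the allyl group, secured by the π-donor oxygen and ring strain against a monosubstituted alkene, and it needs insertion between C9 and the former CCl2 carbon, secured by the regiodefined enol ether of step 5. Limiting base, with bromoform in slight excess, should keep alkoxide from desilylating 7 or enolising 9.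

**Step 7**
Reactants: 9 (S)-4-allyl-2-bromo-4-[1-(2,4,6-triisopropylphenyl)ethoxy]cyclopent-2-en-1-one
Product: 10 (S)-4-allyl-2-bromo-4-hydroxycyclopent-2-en-1-one
Conditions: TFA, CH2Cl2, 0 °C; aq. NaHCO3
Reagents that add atoms: none
Why: Acidolysis (E1) of the 1-arylethyl ether: the electron-rich benzylic cation should form far more easily than a cation at C12 next to the enone, so the C12–O bond is not broken and the tertiary carbinol is released with its configuration intact.

**Step 8**
Reactants: 10 (S)-4-allyl-2-bromo-4-hydroxycyclopent-2-en-1-one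
Product: 11 (S)-4-allyl-2-bromo-4-(triethylsilyloxy)cyclopent-2-en-1-one
Conditions: TESOTf, 2,6-lutidine, CH2Cl2, −78 °C
Reagents that add atoms: triethylsilyl trifluoromethanesulfonate CC[Si](CC)(CC)OS(=O)(=O)C(F)(F)F
Why: Silylation of the tertiary alcohol; the ether blocks the retro-aldol opening of the C8–C12 bond that a free alkoxide would allow, and which would racemise C12, in the basic steps that follow.

**Step 9**
Reactants: 11 (S)-4-allyl-2-bromo-4-(triethylsilyloxy)cyclopent-2-en-1-one
Product: 13 2-[(S)-3-bromo-4-oxo-1-(triethylsilyloxy)cyclopent-2-en-1-yl]acetaldehyde, via ozonide 12 (not isolated)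
Conditions: O3, CH2Cl2, −78 °C (Sudan III as end-point indicator); PPh3, −78 °C → rt
Reagents that add atoms: ozone [O-][O+]=O
Why: Ozonolysis with reductive work-up; the electron-rich terminal alkene should be cleaved much faster than the electron-poor bromo-enone double bond.

**Step 10**
Reactants: 14 (Z)-hex-3-en-1-ol
Product: 15 (Z)-1-iodohex-3-ene
Conditions: I2, PPh3, imidazole, CH2Cl2, 0 °C
Reagents that add atoms: iodine II
Why: Appel-type iodination of a primary alcohol by SN2 displacement of the oxyphosphonium group; the Z double bond (17Z of the target) is not touched.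

**Step 11**
Reactants: 15 (Z)-1-iodohex-3-ene
Product: 16 [(Z)-hex-3-en-1-yl]triphenylphosphonium iodide
Conditions: PPh3, MeCN, reflux
Reagents that add atoms: triphenylphosphine c1ccc(cc1)P(c1ccccc1)c1ccccc1
Why: SN2 quaternisation of triphenylphosphine by a primary iodide.

**Step 12**
Reactants: 16 [(Z)-hex-3-en-1-yl]triphenylphosphonium iodide; 13 2-[(S)-3-bromo-4-oxo-1-(triethylsilyloxy)cyclopent-2-en-1-yl]acetaldehyde
Product: 18 (S)-2-bromo-4-[(2Z,5Z)-octa-2,5-dien-1-yl]-4-(triethylsilyloxy)cyclopent-2-en-1-one, via ylide 17 (not isolated)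
Conditions: 16, NaHMDS, THF, −78 → 0 °C; then 13, −78 °C (1.05 equiv of ylide)
Reagents that add atoms: none
Why: Wittig reaction of a non-stabilised ylide under lithium-free conditions, which should give the 14Z alkene through the kinetically favoured cis-oxaphosphetane; at −78 °C the aldehyde is expected to react well before the ketone of the enone, whose β-carbon is shielded by the quaternary C12.

**Step 13**
Reactants: 19 2-deoxy-L-ribose
Product: 20 methyl (2E,5R,6S)-5,6,7-trihydroxyhept-2-enoate
Conditions: Ph3P=CHCO2Me, PhCO2H (cat.), THF, reflux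
Reagents that add atoms: methyl (triphenylphosphoranylidene)acetate COC(=O)C=P(c1ccccc1)(c1ccccc1)c1ccccc1
Why: Wittig reaction of a stabilised ylide with the open-chain aldehyde form of the lactol; the two carbinol centres of the sugar become C5 and C6 of the target and are not touched.

**Step 14**
Reactants: 20 methyl (2E,5R,6S)-5,6,7-trihydroxyhept-2-enoate
Product: 21 methyl (2E,5R,6S)-5,6,7-tris(triethylsilyloxy)hept-2-enoate
Conditions: TESCl, imidazole, DMF, 0 °C → rt
Reagents that add atoms: chlorotriethylsilane CC[Si](Cl)(CC)CC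
Why: Exhaustive silylation; it prevents oxa-Michael closure onto the enoate and later lactonisation of the 5-hydroxy ester.

**Step 15**
Reactants: 21 methyl (2E,5R,6S)-5,6,7-tris(triethylsilyloxy)hept-2-enoate
Product: 22 methyl (5R,6S)-5,6,7-tris(triethylsilyloxy)heptanoate
Conditions: H2 (1 atm), Pd/C, EtOAc, rt
Reagents that add atoms: none
Why: Catalytic hydrogenation of the conjugated alkene; the silyl ethers are not allylic and should survive in a non-protic solvent.

**Step 16**
Reactants: 22 methyl (5R,6S)-5,6,7-tris(triethylsilyloxy)heptanoate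
Product: 23 methyl (5R,6R)-7-oxo-5,6-bis(triethylsilyloxy)heptanoate
Conditions: (COCl)2, DMSO, CH2Cl2, −78 → −30 °C; Et3N, −78 °C → rt
Reagents that add atoms: none
Why: Swern conditions oxidise a primary triethylsilyl ether directly to the aldehyde, since the activated sulfonium species displaces the less hindered silyl group, while the secondary silyl ethers stay; the low temperature should avoid epimerisation at C6.

**Step 17**
Reactants: 18 (S)-2-bromo-4-[(2Z,5Z)-octa-2,5-dien-1-yl]-4-(triethylsilyloxy)cyclopent-2-en-1-one; 23 methyl (5R,6R)-7-oxo-5,6-bis(triethylsilyloxy)heptanoate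
Product: 25 aldol adduct, methyl 7-[3-bromo-2-oxo-5-[(2Z,5Z)-octa-2,5-dien-1-yl]-5-(triethylsilyloxy)cyclopent-3-en-1-yl]-7-hydroxy-5,6-bis(triethylsilyloxy)heptanoate (C5, C6 and the ring carbinol carbon as in 23 and 18; mixture at C7 and C8), via lithium enolate 24 (not isolated)
Conditions: LDA (commercial solution), THF, −78 °C; then 23, −78 °C; aq. NH4Cl
Reagents that add atoms: none
Why: Directed aldol addition: the cross-conjugated lithium enolate can form only at C8, because C10 bears no hydrogen and C12 is quaternary; the new centres at C7 and C8 need no control because both are lost in step 18.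

**Step 18**
Reactants: 25 aldol adduct
Product: 27 methyl (5R,6S,7Z)-7-[(2R)-4-bromo-2-[(2Z,5Z)-octa-2,5-dien-1-yl]-5-oxo-2-(triethylsilyloxy)cyclopent-3-en-1-ylidene]-5,6-bis(triethylsilyloxy)heptanoate, via mesylate 26 (not isolated)
Conditions: MsCl, Et3N, CH2Cl2, −20 °C; then DBU, 0 °C → rt
Reagents that add atoms: none
Why: Mesylation and E1cB elimination: in the C8 enolate the branched C6 substituent should avoid the fully substituted C12, with its silyloxy and octadienyl groups (allylic 1,3-strain), and lie on the side of the C9 oxygen, so loss of mesylate should give the 7Z alkene, which for the same reason is expected to be the more stable isomer.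

**Step 19**
Reactants: 27 methyl (5R,6S,7Z)-7-[(2R)-4-bromo-2-[(2Z,5Z)-octa-2,5-dien-1-yl]-5-oxo-2-(triethylsilyloxy)cyclopent-3-en-1-ylidene]-5,6-bis(triethylsilyloxy)heptanoate
Product: 28 methyl (5R,6S,7Z)-7-[(2R)-4-bromo-2-hydroxy-2-[(2Z,5Z)-octa-2,5-dien-1-yl]-5-oxocyclopent-3-en-1-ylidene]-5,6-dihydroxyheptanoate (CNP0241880.1)
Conditions: HF·pyridine, pyridine, THF, 0 °C → rt
Reagents that add atoms: none
Why: Fluoride-driven cleavage of the three triethylsilyl ethers under buffered, weakly acidic conditions, which avoids the base-induced retro-aldol at C12 and should spare the Z-γ-hydroxy-enone and the skipped diene.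

**Compound list**
1 | 1-(2,4,6-triisopropylphenyl)ethanol (one enantiomer; the structures do not show the hand of this inductor, free or attached) | CC(O)c1c(C(C)C)cc(C(C)C)cc1C(C)C | starting material
2 | but-3-enoic acid | C=CCC(=O)O | starting material
3 | 1-(2,4,6-triisopropylphenyl)ethyl but-3-enoate | C=CCC(=O)OC(C)c1c(C(C)C)cc(C(C)C)cc1C(C)C | intermediate
4 | 1,3,5-triisopropyl-2-[1-(penta-1,4-dien-2-yloxy)ethyl]benzene | C=CCC(=C)OC(C)c1c(C(C)C)cc(C(C)C)cc1C(C)C | intermediate
5 | (S)-3-allyl-2,2-dichloro-3-[1-(2,4,6-triisopropylphenyl)ethoxy]cyclobutan-1-one | C=CC[C@@]1(OC(C)c2c(C(C)C)cc(C(C)C)cc2C(C)C)C(Cl)(Cl)C(=O)C1 | intermediate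
6 | (2RS,3S)-3-allyl-2-chloro-3-[1-(2,4,6-triisopropylphenyl)ethoxy]cyclobutan-1-one | C=CC[C@@]1(OC(C)c2c(C(C)C)cc(C(C)C)cc2C(C)C)C(Cl)C(=O)C1 | intermediate
7 | {[(S)-3-allyl-3-[1-(2,4,6-triisopropylphenyl)ethoxy]cyclobut-1-en-1-yl]oxy}trimethylsilane | C=CC[C@@]1(OC(C)c2c(C(C)C)cc(C(C)C)cc2C(C)C)C=C(O[Si](C)(C)C)C1 | intermediate
8 | (3S)-3-allyl-5,5-dibromo-3-[1-(2,4,6-triisopropylphenyl)ethoxy]-1-(trimethylsilyloxy)bicyclo[2.1.0]pentane (bridgeheads unspecified) | C=CC[C@@]1(OC(C)c3c(C(C)C)cc(C(C)C)cc3C(C)C)C2C(Br)(Br)C2(O[Si](C)(C)C)C1 | intermediate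
9 | (S)-4-allyl-2-bromo-4-[1-(2,4,6-triisopropylphenyl)ethoxy]cyclopent-2-en-1-one | C=CC[C@@]1(OC(C)c2c(C(C)C)cc(C(C)C)cc2C(C)C)C=C(Br)C(=O)C1 | intermediate
10 | (S)-4-allyl-2-bromo-4-hydroxycyclopent-2-en-1-one | C=CC[C@@]1(O)C=C(Br)C(=O)C1 | intermediate
11 | (S)-4-allyl-2-bromo-4-(triethylsilyloxy)cyclopent-2-en-1-one | C=CC[C@@]1(O[Si](CC)(CC)CC)C=C(Br)C(=O)C1 | intermediate
12 | (S)-2-bromo-4-(1,2,4-trioxolan-3-ylmethyl)-4-(triethylsilyloxy)cyclopent-2-en-1-one (ozonide, trioxolane carbon unspecified) | C1OC(C[C@@]2(O[Si](CC)(CC)CC)C=C(Br)C(=O)C2)OO1 | intermediate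
13 | 2-[(S)-3-bromo-4-oxo-1-(triethylsilyloxy)cyclopent-2-en-1-yl]acetaldehyde | O=CC[C@@]1(O[Si](CC)(CC)CC)C=C(Br)C(=O)C1 | intermediate
14 | (Z)-hex-3-en-1-ol | CC/C=C\CCO | starting material
15 | (Z)-1-iodohex-3-ene | CC/C=C\CCI | intermediate
16 | [(Z)-hex-3-en-1-yl]triphenylphosphonium iodide | CC/C=C\CC[P+](c1ccccc1)(c1ccccc1)c1ccccc1.[I-] | intermediate
17 | [(Z)-hex-3-en-1-ylidene]triphenylphosphorane | CC/C=C\CC=P(c1ccccc1)(c1ccccc1)c1ccccc1 | intermediate
18 | (S)-2-bromo-4-[(2Z,5Z)-octa-2,5-dien-1-yl]-4-(triethylsilyloxy)cyclopent-2-en-1-one | CC/C=C\C/C=C\C[C@@]1(O[Si](CC)(CC)CC)C=C(Br)C(=O)C1 | intermediate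
19 | 2-deoxy-L-ribose (2-deoxy-L-erythro-pentopyranose) | OC1C[C@@H](O)[C@@H](O)CO1 | starting material
20 | methyl (2E,5R,6S)-5,6,7-trihydroxyhept-2-enoate | OC[C@H](O)[C@H](O)C/C=C/C(=O)OC | intermediate
21 | methyl (2E,5R,6S)-5,6,7-tris(triethylsilyloxy)hept-2-enoate | CC[Si](CC)(CC)OC[C@H](O[Si](CC)(CC)CC)[C@H](O[Si](CC)(CC)CC)C/C=C/C(=O)OC | intermediate
22 | methyl (5R,6S)-5,6,7-tris(triethylsilyloxy)heptanoate | CC[Si](CC)(CC)OC[C@H](O[Si](CC)(CC)CC)[C@H](O[Si](CC)(CC)CC)CCCC(=O)OC | intermediate
23 | methyl (5R,6R)-7-oxo-5,6-bis(triethylsilyloxy)heptanoate | O=C[C@H](O[Si](CC)(CC)CC)[C@H](O[Si](CC)(CC)CC)CCCC(=O)OC | intermediate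
24 | lithium (S)-2-bromo-4-[(2Z,5Z)-octa-2,5-dien-1-yl]-4-(triethylsilyloxy)cyclopenta-1,5-dien-1-olate (C8 enolate of 18) | CC/C=C\C/C=C\C[C@@]1(O[Si](CC)(CC)CC)C=C(Br)C(O[Li])=C1 | intermediate
25 | aldol adduct: methyl 7-[3-bromo-2-oxo-5-[(2Z,5Z)-octa-2,5-dien-1-yl]-5-(triethylsilyloxy)cyclopent-3-en-1-yl]-7-hydroxy-5,6-bis(triethylsilyloxy)heptanoate (mixture at C7 and C8) | CC/C=C\C/C=C\C[C@@]1(O[Si](CC)(CC)CC)C=C(Br)C(=O)C1C(O)[C@H](O[Si](CC)(CC)CC)[C@H](O[Si](CC)(CC)CC)CCCC(=O)OC | intermediate
26 | 7-O-methanesulfonate of 25 | CC/C=C\C/C=C\C[C@@]1(O[Si](CC)(CC)CC)C=C(Br)C(=O)C1C(OS(C)(=O)=O)[C@H](O[Si](CC)(CC)CC)[C@H](O[Si](CC)(CC)CC)CCCC(=O)OC | intermediate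
27 | methyl (5R,6S,7Z)-7-[(2R)-4-bromo-2-[(2Z,5Z)-octa-2,5-dien-1-yl]-5-oxo-2-(triethylsilyloxy)cyclopent-3-en-1-ylidene]-5,6-bis(triethylsilyloxy)heptanoate | CC/C=C\C/C=C\C[C@@]1(O[Si](CC)(CC)CC)C=C(Br)C(=O)/C1=C\[C@H](O[Si](CC)(CC)CC)[C@H](O[Si](CC)(CC)CC)CCCC(=O)OC | intermediate
28 | methyl (5R,6S,7Z)-7-[(2R)-4-bromo-2-hydroxy-2-[(2Z,5Z)-octa-2,5-dien-1-yl]-5-oxocyclopent-3-en-1-ylidene]-5,6-dihydroxyheptanoate; methyl (5R,6S,7Z,12R,14Z,17Z)-10-bromo-5,6,12-trihydroxy-9-oxoprosta-7,10,14,17-tetraenoate | CC/C=C\C/C=C\C[C@@]1(O)C=C(Br)C(=O)/C1=C\[C@H](O)[C@H](O)CCCC(=O)OC | target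

**Step count and risks**
Total step count: 19. Longest linear sequence: 13 steps (steps 1–9, 12, 17, 18, 19).

Most likely to fail, step 18: the elimination may lose geometric control. In the enolate the C7 substituent could turn toward C12 instead of toward the C9 oxygen, or the enone could equilibrate by reversible conjugate addition of the amidine base. The fallback sets out from 18. Its lithium enolate is C-phosphinylated with bis(2,2,2-trifluoroethyl) phosphorochloridite to the β-keto phosphonite bis(2,2,2-trifluoroethyl) [3-bromo-2-oxo-5-(octa-2,5-dienyl)-5-(triethylsilyloxy)cyclopent-3-en-1-yl]phosphonite F1 and oxidised with tert-butyl hydroperoxide to the corresponding β-keto phosphonate F2. A Still–Gennari-type Horner–Wadsworth–Emmons reaction of F2 (KHMDS, 18-crown-6, THF, −78 °C) with aldehyde 23 should then join C7 to C8 under kinetic control with C6 cis to the C9 carbonyl, and comes back to the route at 27.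

Second, step 6: alkoxide may desilylate the enol ether before the carbene adds, the carbene may also add to the allyl group, or excess base may enolise the product toward loss of the C12 ether. The fallback sets out from 7. Simmons–Smith cyclopropanation (Et2Zn, CH2I2, 0 °C) of the enol ether bond gives the siloxybicyclopentane (3S)-3-allyl-3-[1-(2,4,6-triisopropylphenyl)ethoxy]-1-(trimethylsilyloxy)bicyclo[2.1.0]pentane F3. One-electron oxidation with FeCl3 in DMF opens its central bond to the ring-enlarged β-chloroketone 4-allyl-3-chloro-4-[1-(2,4,6-triisopropylphenyl)ethoxy]cyclopentan-1-one F4, and NaOAc in MeOH eliminates HCl to the enone (S)-4-allyl-4-[1-(2,4,6-triisopropylphenyl)ethoxy]cyclopent-2-en-1-one F5. Nucleophilic epoxidation (H2O2, NaOH, MeOH, 0 °C) touches only the enone and gives the epoxy ketone 4-allyl-4-[1-(2,4,6-triisopropylphenyl)ethoxy]-6-oxabicyclo[3.1.0]hexan-2-one F6. Aqueous HBr in THF at 0 °C should then open the oxirane at the carbon α to the ketone, dehydrate to the 2-bromo-enone and cleave the acid-labile inductor ether in the same operation, and comes back to the route at 10.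

Third, step 3: facial selectivity of the cycloaddition may be poor with a 1,1-disubstituted enol ether, giving a diastereomer mixture that erodes the yield of (S)-5. The fallback sets out from 2 and moves the source of asymmetry from the cycloaddition to an enantiotopic deprotonation. Esterification with 4-methoxybenzyl alcohol gives 4-methoxybenzyl but-3-enoate F7; Petasis methylenation gives the enol ether 1-methoxy-4-[(penta-1,4-dien-2-yloxy)methyl]benzene F8; dichloroketene cycloaddition gives racemic 3-allyl-2,2-dichloro-3-(4-methoxybenzyloxy)cyclobutan-1-one F9; exhaustive Zn/AcOH reduction gives the achiral 3-allyl-3-(4-methoxybenzyloxy)cyclobutan-1-one F10. Deprotonation with C2-symmetric lithium bis(1-phenylethyl)amide (enantiomer chosen for the S silyl enol ether) in the presence of TMSCl at −100 °C selects one of the two enantiotopic α-methylene groups and gives {[(S)-3-allyl-3-(4-methoxybenzyloxy)cyclobut-1-en-1-yl]oxy}trimethylsilane F11. Bromoform and KOtBu then give, through the dibromobicyclopentane F12, (S)-4-allyl-2-bromo-4-(4-methoxybenzyloxy)cyclopent-2-en-1-one F13, and DDQ in wet CH2Cl2 removes the 4-methoxybenzyl group, which comes back to the route at 10.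

Further compounds
F1 | step 18 | bis(2,2,2-trifluoroethyl) [3-bromo-2-oxo-5-[(2Z,5Z)-octa-2,5-dien-1-yl]-5-(triethylsilyloxy)cyclopent-3-en-1-yl]phosphonite | CC/C=C\C/C=C\C[C@@]1(O[Si](CC)(CC)CC)C=C(Br)C(=O)C1P(OCC(F)(F)F)OCC(F)(F)F
F2 | step 18 | bis(2,2,2-trifluoroethyl) [3-bromo-2-oxo-5-[(2Z,5Z)-octa-2,5-dien-1-yl]-5-(triethylsilyloxy)cyclopent-3-en-1-yl]phosphonate | CC/C=C\C/C=C\C[C@@]1(O[Si](CC)(CC)CC)C=C(Br)C(=O)C1P(=O)(OCC(F)(F)F)OCC(F)(F)F
F3 | step 6 | (3S)-3-allyl-3-[1-(2,4,6-triisopropylphenyl)ethoxy]-1-(trimethylsilyloxy)bicyclo[2.1.0]pentane | C=CC[C@@]1(OC(C)c3c(C(C)C)cc(C(C)C)cc3C(C)C)C2CC2(O[Si](C)(C)C)C1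
F4 | step 6 | (4S)-4-allyl-3-chloro-4-[1-(2,4,6-triisopropylphenyl)ethoxy]cyclopentan-1-one | C=CC[C@@]1(OC(C)c2c(C(C)C)cc(C(C)C)cc2C(C)C)C(Cl)CC(=O)C1
F5 | step 6 | (S)-4-allyl-4-[1-(2,4,6-triisopropylphenyl)ethoxy]cyclopent-2-en-1-one | C=CC[C@@]1(OC(C)c2c(C(C)C)cc(C(C)C)cc2C(C)C)C=CC(=O)C1
F6 | step 6 | (4S)-4-allyl-4-[1-(2,4,6-triisopropylphenyl)ethoxy]-6-oxabicyclo[3.1.0]hexan-2-one | C=CC[C@@]1(OC(C)c3c(C(C)C)cc(C(C)C)cc3C(C)C)C2OC2C(=O)C1
F7 | step 3 | 4-methoxybenzyl but-3-enoate | C=CCC(=O)OCc1ccc(OC)cc1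
F8 | step 3 | 1-methoxy-4-[(penta-1,4-dien-2-yloxy)methyl]benzene | C=CCC(=C)OCc1ccc(OC)cc1
F9 | step 3 | rac-3-allyl-2,2-dichloro-3-(4-methoxybenzyloxy)cyclobutan-1-one | C=CCC1(OCc2ccc(OC)cc2)CC(=O)C1(Cl)Cl
F10 | step 3 | 3-allyl-3-(4-methoxybenzyloxy)cyclobutan-1-one | C=CCC1(OCc2ccc(OC)cc2)CC(=O)C1
F11 | step 3 | {[(S)-3-allyl-3-(4-methoxybenzyloxy)cyclobut-1-en-1-yl]oxy}trimethylsilane | C=CC[C@@]1(OCc2ccc(OC)cc2)C=C(O[Si](C)(C)C)C1
F12 | step 3 | (3S)-3-allyl-5,5-dibromo-3-(4-methoxybenzyloxy)-1-(trimethylsilyloxy)bicyclo[2.1.0]pentane | C=CC[C@@]1(OCc3ccc(OC)cc3)C2C(Br)(Br)C2(O[Si](C)(C)C)C1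
F13 | step 3 | (S)-4-allyl-2-bromo-4-(4-methoxybenzyloxy)cyclopent-2-en-1-one | C=CC[C@@]1(OCc2ccc(OC)cc2)C=C(Br)C(=O)C1
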